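**Plan**
1. Retrosynthesis: the tiglate C8–O acyl bond is cut and C3 and C8 are taken back to ketones. Both carbons carry oxygen and sit 1,6 across the ten-membered ring, so reconnecting C3–C8 folds the macrocycle into a cis-fused hexahydronaphthalene ring-fusion diol in which C4=C5 (ring A) and C1=C2 (ring B) are each held Z inside a cyclohexene.
2. The bicycle is then cut at the lactone C12–O6 bond and the C6 and C12 oxygens (two allylic oxidations), at C10–C14 (methyl addition), C1=C2 (metathesis), C2–C3 and C1–C10 (two vinyl additions), C8–C9 (enolate alkylation) and C8–O (Rubottom oxidation). This leaves (S)-carvone as ring A.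
3. Forward: ring A is carvone; ring B is closed on it by metathesis; the lactone ring follows by oxidative lactonisation; the ten-membered ring appears last by cleaving the bond shared by rings A and B, with no macrocyclisation.
4. Stereochemistry: C7 comes from (S)-carvone and steers the C8 alkylation; the C8 silyloxy group steers the C3 vinyl addition (cis glycol); the cis-fused bicycle sets C10 (convex-face methyl addition) and C6 (hindered hydride anti to the C7/C8 substituents). After cleavage the C10 hydroxyl directs the C8 reduction (1,3-anti) and the C3 carbonyl is reduced from its open face; both ring alkenes are Z by construction and the tiglate is E from the reagent.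

Key step: step 12

Remark (numbering): germacrane numbering is used for every intermediate: C3 = carvone carbonyl carbon, C4 (CH3 = C15), C5, C6, C7 (isopropenyl = C11, C12, C13), C8 = α′-carbon; C9, C10 (CH3 = C14), C1 and C2 are added later.
Assumption: in 22, 23 and 25 the C10 hydroxyl and the C3 carbonyl, held close by the Z C1=C2 bond, are taken to close reversibly to a 3,10-hemiketal; the compounds are drawn open, and steps 13 and 15 run through the open tautomer.

**Route**

Step 1
Reactants: 1 (S)-(+)-carvone
Product: 3 triethylsilyl dienol ether of carvone (C3–OSiEt3; C3=C8 and C4=C5), via lithium dienolate 2 (not isolated)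
Conditions: LiN(iPr)2, THF, −78 °C; Et3SiCl, −78 to 0 °C
Reagents that add atoms: chlorotriethylsilane, CC[Si](Cl)(CC)CC
Why: Kinetic deprotonation of the enone by LiN(iPr)2 occurs at the α′-carbon C8, and O-silylation of the cross-conjugated dienolate (silyl enol ether formation) leaves the C7 stereocentre untouched.

Step 2
Reactants: 3 triethylsilyl dienol ether of carvone
Product: 5 trans-C8-(triethylsilyloxy)carvone, via silyloxy epoxide 4 (not isolated)
Conditions: mCPBA (1.0 equiv), NaHCO3, CH2Cl2, −20 to 0 °C
Reagents that add atoms: mCPBA, OOC(=O)c1cccc(Cl)c1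
Why: Rubottom oxidation: the peracid epoxidises the most electron-rich double bond, the silyl enol ether C3=C8, and the silyloxy epoxide opens with 1,4-silyl migration to the α-silyloxy ketone, the new C8 centre (oxygen anti to the isopropenyl group) being of no consequence because it is planarised again in step 3.

Step 3
Reactants: 5 trans-C8-(triethylsilyloxy)carvone; 6 2-bromo-N-methoxy-N-methylacetamide
Product: 8 C8-alkylated silyloxy ketone (amide arm trans and OSiEt3 cis to the isopropenyl group), via lithium enolate 7 (not isolated)
Conditions: LiN(iPr)2, THF, −78 °C; then 6, DMPU, −78 to −30 °C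
Reagents that add atoms: 2-bromo-N-methoxy-N-methylacetamide (6), CON(C)C(=O)CBr
Why: Enolate alkylation: C8–H is the only α-hydrogen of the enone, so LiN(iPr)2 should give the tetrasubstituted α-silyloxy enolate, and the activated primary α-bromo amide is attacked on the enolate face anti to the adjacent C7 isopropenyl group, which places the new C9 arm trans and the silyloxy group cis to C11.

Step 4
Reactants: 8 C8-alkylated silyloxy ketone; 9 vinylmagnesium bromide
Product: 10 dienyl ketone (C3 vinyl carbinol; C8 arm CH2C(=O)CH=CH2)
Conditions: CH2=CHMgBr (5 equiv), THF, −78 to 0 °C; inverse quench into cold aq. citric acid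
Reagents that add atoms: vinylmagnesium bromide (9), C=C[Mg]Br
Why: Grignard 1,2-addition combined with a Weinreb ketone synthesis: at C3 the vinyl group enters by axial attack anti to the axial, non-chelating C8 silyloxy group (Felkin–Anh polar model) and anti to the isopropenyl group, so the new C3 hydroxyl is cis to O8 and the vinyl group cis to the C9 arm, while the N-methoxy-N-methylamide is held as its magnesium chelate until the acidic quench and then gives the vinyl ketone.

Step 5
Reactants: 10 dienyl ketone
Product: 11 cis-fused bicyclic enone (ring B: C10=O, C1=C2)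
Conditions: RuCl2(=CHPh)(H2IMes)(PCy3) (second-generation Grubbs catalyst, 5 mol%), CH2Cl2 (5 mM), 40 °C
Reagents that add atoms: none
Why: Ring-closing metathesis between the two monosubstituted alkenes, which lie on the same face of ring A, closes the cis-fused six-membered ring B with loss of ethene and fixes C1=C2 as Z, the 1,1-disubstituted isopropenyl and the trisubstituted C4=C5 alkenes being much slower partners.

Step 6
Reactants: 11 cis-fused bicyclic enone; 12 methyllithium
Product: 13 bicyclic diene diol (C10 tertiary alcohol)
Conditions: MeLi (3 equiv), THF, −78 °C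
Reagents that add atoms: methyllithium (12), [Li]C
Why: 1,2-Addition of methyllithium to the enone carbonyl: in the cis-fused bicycle C7 is axial on ring B and shields the concave face, so the methyl group should enter C10 from the convex face that carries the two angular oxygens, giving the C10 alcohol with CH3 cis and OH trans to them, which is the configuration of the target.

Step 7
Reactants: 13 bicyclic diene diol
Product: 14 C6 enone (C6=O conjugated with C4=C5)
Conditions: Rh2(caprolactamate)4 (1 mol%), t-BuOOH (5 equiv), NaHCO3, CH2Cl2, 25 °C
Reagents that add atoms: tert-butyl hydroperoxide, CC(C)(C)OO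
Why: Dirhodium-caprolactamate-catalysed allylic oxidation by tert-butylperoxyl radicals: C6 is the only ring methylene allylic to the electron-rich trisubstituted C4=C5 bond (C3 is quaternary and C1=C2 has no allylic hydrogen), so hydrogen abstraction and oxygenation there should give the C6 enone, as in related oxidations of cyclohexene methylenes in the presence of an isopropenyl group.

Step 8
Reactants: 14 C6 enone
Product: 15 C12 allylic alcohol (isopropenyl CH3 turned into CH2OH)
Conditions: SeO2 (0.3 equiv), t-BuOOH (2 equiv), CH2Cl2, 0 to 25 °C
Reagents that add atoms: tert-butyl hydroperoxide, CC(C)(C)OO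
Why: SeO2-catalysed allylic hydroxylation (Riley-type ene reaction and [2,3]-shift) takes place at the methyl group of the isopropenyl unit, the only remaining nucleophilic alkene with allylic hydrogens now that C4=C5 is part of an enone, and gives the C12 allylic alcohol.

Step 9
Reactants: 15 C12 allylic alcohol
Product: 16 C6,C12-diol (C6–OH cis to the C7 side chain)
Conditions: LiBH(s-Bu)3 (4 equiv), THF, −78 °C; then H2O
Reagents that add atoms: none
Why: 1,2-Reduction of the β,β-disubstituted enone by the bulky LiBH(s-Bu)3: hydride is delivered to C6 on the face opposite the adjacent C7 side chain and the axial C8 silyloxy group, so the C6 hydroxyl should result cis to C11 as the lactone requires.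

Step 10
Reactants: 16 C6,C12-diol
Product: 19 cis-fused α-methylene lactone silyl ether, via hydroxy enal 17 (not isolated), via lactol 18 (not isolated)
Conditions: TEMPO (0.2 equiv), PhI(OAc)2 (2.5 equiv), CH2Cl2, 25 °C
Reagents that add atoms: none
Why: Oxidative lactonisation of a 1,4-diol: the oxoammonium species from TEMPO oxidises the primary allylic alcohol to the enal 17, the cis C6 hydroxyl closes it to the lactol 18 and a second oxidation gives the cis-fused α-methylene-γ-butyrolactone, while the tertiary alcohols and the silylated glycol are inert.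

Step 11
Reactants: 19 cis-fused α-methylene lactone silyl ether
Product: 20 lactone triol (ring-fusion cis-diol at C3/C8; C10–OH free)
Conditions: HF·pyridine, pyridine, THF, 0 to 25 °C
Reagents that add atoms: none
Why: Fluoride-induced cleavage of the tertiary triethylsilyl ether (desilylation) under pyridine-buffered conditions frees the C8 hydroxyl without harming the α-methylene lactone or the tertiary allylic alcohols.

Step 12
Reactants: 20 lactone triol
Product: 22 ten-membered (1Z,4Z)-diene-3,8-dione lactone, via cyclic lead diester 21 (not isolated)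
Conditions: Pb(OAc)4 (1.1 equiv), CH2Cl2, −20 to 0 °C
Reagents that add atoms: none
Why: The ring-fusion hydroxyls at C3 and C8 are cis (O–C–C–O dihedral near 60° in the cis-fused bicycle) and exchange two acetates on tetravalent lead to give the five-membered cyclic diester 21, which collapses in a concerted two-electron fragmentation to the C3 and C8 ketones and divalent lead diacetate. The closest known reaction is the Criegee glycol cleavage of cis-decalin-9,10-diols to cyclodecane-1,6-diones. No ring is closed by bond formation: the ten-membered ring appears by ring expansion, through scission of the bond shared by six-membered rings A and B, so no macrocyclisation and no ring-closure mode is involved. No stereocentre is created (C3 and C8 become sp2 and their configurations, set only to make the glycol cis, are erased), and C1=C2 and C4=C5 are delivered Z because each was an endocyclic cyclohexene bond. The step needs cleavage of this glycol only: the C10 alcohol has no vicinal hydroxyl and cannot form the cyclic diester, and at or below 0 °C tetravalent lead should not attack the alkenes, the α-methylene lactone or the tertiary allylic alcohol. Acetic acid is the only by-product in solution, so the base-sensitive β-hydroxy ketone product is never exposed to base.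

Step 13
Reactants: 22 ten-membered diene-3,8-dione lactone
Product: 23 C8 alcohol (3-ketone; C8–OH 1,3-anti to C10–OH)
Conditions: Me4NBH(OAc)3, MeCN/AcOH (1:1), −30 °C
Reagents that add atoms: none
Why: Evans–Saksena reduction: the C10 hydroxyl exchanges onto boron and delivers hydride intramolecularly through a six-membered chair transition state to the C8 carbonyl, which should give the 1,3-anti diol (C8–OH trans to C10–OH, the 8R configuration), whereas the less electrophilic conjugated C3 carbonyl is out of reach of a six-membered delivery and is not reduced by this mild reagent.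

Step 14
Reactants: 23 C8 alcohol; 24 tigloyl chloride
Product: 25 C8 tiglate 3-ketone
Conditions: 24, pyridine, DMAP (cat.), CH2Cl2, 0 °C
Reagents that add atoms: tigloyl chloride (24), C/C=C(\C)C(Cl)=O
Why: Acylation of the only secondary alcohol by the acid chloride under nucleophilic catalysis (esterification) leaves the tertiary C10 hydroxyl untouched and keeps the E geometry of the tigloyl group.

Step 15
Reactants: 25 C8 tiglate 3-ketone
Product: 26 target CNP0262559.2
Conditions: NaBH4, CeCl3·7H2O, MeOH, −78 °C
Reagents that add atoms: none
Why: Luche 1,2-reduction: with the carbonyl oxygen held next to the C10 hydroxyl by the Z C1=C2 bond, one face of C3 is covered by the C4–C9 span of the ring and hydride should enter from the open face that also carries the C10 methyl group, giving the C3 alcohol cis to the C10 hydroxyl (3R), while the α-methylene lactone and the tiglate are not reduced at −78 °C.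

**Compound list**

1 | (S)-(+)-carvone | CC1=CC[C@@H](CC1=O)C(C)=C | starting material
2 | lithium dienolate of carvone (C3–OLi, C3=C8) | CC1=CC[C@@H](C=C1[O-])C(C)=C.[Li+] | intermediate
3 | triethylsilyl dienol ether of carvone (C3–OSiEt3; C3=C8 and C4=C5) | CC1=CC[C@@H](C=C1O[Si](CC)(CC)CC)C(C)=C | intermediate
4 | silyloxy epoxide (C3–C8 oxirane trans to the isopropenyl group, C3 bearing OSiEt3) | CC1=CC[C@@H]([C@H]2O[C@@]12O[Si](CC)(CC)CC)C(C)=C | intermediate
5 | trans-C8-(triethylsilyloxy)carvone (OSiEt3 trans to the C7 isopropenyl group) | CC1=CC[C@@H]([C@@H](O[Si](CC)(CC)CC)C1=O)C(C)=C | intermediate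
6 | 2-bromo-N-methoxy-N-methylacetamide | CON(C)C(=O)CBr | starting material
7 | lithium enolate of 5 (C3–OLi, C3=C8, C8–OSiEt3) | CC1=CC[C@@H](C(O[Si](CC)(CC)CC)=C1[O-])C(C)=C.[Li+] | intermediate
8 | C8-alkylated silyloxy ketone: carvone with, at C8, OSiEt3 cis and CH2C(=O)N(OMe)Me trans to the C7 isopropenyl group | CC1=CC[C@@H]([C@@](O[Si](CC)(CC)CC)(CC(=O)N(C)OC)C1=O)C(C)=C | intermediate
9 | vinylmagnesium bromide | C=C[Mg]Br | starting material
10 | dienyl ketone: C3 tertiary alcohol with vinyl group (C3–OH cis to C8–OSiEt3, vinyl cis to the C9 arm); C8 arm CH2C(=O)CH=CH2 | CC1=CC[C@@H]([C@@](O[Si](CC)(CC)CC)(CC(=O)C=C)[C@@]1(O)C=C)C(C)=C | intermediate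
11 | cis-fused bicyclic enone: ring B cyclohexenone (C10=O, C1=C2); C3–OH and C8–OSiEt3 cis at the ring fusion, on the face of the C7 isopropenyl group | CC1=CC[C@H](C(C)=C)[C@@]2(O[Si](CC)(CC)CC)CC(=O)C=C[C@@]12O | intermediate
12 | methyllithium | [Li]C | starting material
13 | bicyclic diene diol: C10 tertiary alcohol, C10–CH3 cis and C10–OH trans to the ring-fusion oxygens | CC1=CC[C@H](C(C)=C)[C@@]2(O[Si](CC)(CC)CC)C[C@@](C)(O)C=C[C@@]12O | intermediate
14 | C6 enone (C6=O conjugated with C4=C5) | CC1=CC(=O)[C@H](C(C)=C)[C@@]2(O[Si](CC)(CC)CC)C[C@@](C)(O)C=C[C@@]12O | intermediate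
15 | C12 allylic alcohol of 14 (2-(hydroxymethyl)vinyl group on C7) | CC1=CC(=O)[C@H](C(CO)=C)[C@@]2(O[Si](CC)(CC)CC)C[C@@](C)(O)C=C[C@@]12O | intermediate
16 | C6,C12-diol (C6–OH cis to the C7 side chain and to C8–OSiEt3) | CC1=C[C@H](O)[C@H](C(CO)=C)[C@@]2(O[Si](CC)(CC)CC)C[C@@](C)(O)C=C[C@@]12O | intermediate
17 | hydroxy enal (C12 aldehyde, C6–OH free) | CC1=C[C@H](O)[C@H](C(C=O)=C)[C@@]2(O[Si](CC)(CC)CC)C[C@@](C)(O)C=C[C@@]12O | intermediate
18 | lactol (C12 hemiacetal closed on O6, anomeric mixture) | CC1=C[C@@H]2OC(O)C(=C)[C@@H]2[C@@]3(O[Si](CC)(CC)CC)C[C@@](C)(O)C=C[C@@]13O | intermediate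
19 | cis-fused α-methylene-γ-butyrolactone (6,12-olide) with C8–OSiEt3, C3–OH and C10–OH | CC1=C[C@@H]2OC(=O)C(=C)[C@@H]2[C@@]3(O[Si](CC)(CC)CC)C[C@@](C)(O)C=C[C@@]13O | intermediate
20 | key-step precursor: α-methylene lactone fused to the hexahydronaphthalene ring-fusion cis-diol (C3–OH and C8–OH cis, on the face of the lactone; C10–OH free) | CC1=C[C@@H]2OC(=O)C(=C)[C@@H]2[C@@]3(O)C[C@@](C)(O)C=C[C@@]13O | intermediate
21 | cyclic lead diester of 20 (O3 and O8 bridged by Pb(OAc)2) | CC1=C[C@@H]2OC(=O)C(=C)[C@@H]2[C@@]3(O[Pb](OC(C)=O)(OC(C)=O)O4)C[C@@](C)(O)C=C[C@@]134 | intermediate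
22 | key-step product: ten-membered (1Z,4Z)-10-hydroxy-3,8-dioxogermacra-1,4,11(13)-trien-6,12-olide | C/C1=C/[C@@H]2OC(=O)C(=C)[C@@H]2C(=O)C[C@@](C)(O)/C=C\C1=O | intermediate
23 | C8 alcohol (8R; C8–OH 1,3-anti to C10–OH; 3-ketone) | C/C1=C/[C@@H]2OC(=O)C(=C)[C@@H]2[C@H](O)C[C@@](C)(O)/C=C\C1=O | intermediate
24 | tigloyl chloride, (E)-2-methylbut-2-enoyl chloride | C/C=C(\C)C(Cl)=O | starting material
25 | C8 tiglate 3-ketone | C/C1=C/[C@@H]2OC(=O)C(=C)[C@@H]2[C@H](OC(=O)/C(C)=C/C)C[C@@](C)(O)/C=C\C1=O | intermediate
26 | target CNP0262559.2 (3R,6S,7R,8R,10R; 1Z,4Z; E-tiglate) | C/C1=C/[C@@H]2OC(=O)C(=C)[C@@H]2[C@H](OC(=O)/C(C)=C/C)C[C@@](C)(O)/C=C\[C@H]1O | target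

**Step count and risks**

Total step count: 15. Longest linear sequence: 15 steps from (S)-carvone (the route is fully linear).

Steps most likely to fail:

1. Step 3. The hindered α-silyloxy enolate may form or alkylate sluggishly: competing γ-deprotonation at C6, O-to-O silyl transfer within the enediolate, or proton transfer from the bromo amide would erode C-alkylation at C8. Fallback (sets out from 5, comes back at 10): the C8 quaternary carbinol is made by addition to a C8 ketone instead of by enolate alkylation. Vinylmagnesium bromide adds to C3 of 5 anti to the isopropenyl group to give the vinyl carbinol silyl ether F1. Bu4NF removes the silyl group to give the diol F2. Dess–Martin periodinane oxidises the secondary C8 alcohol to the α-ketol F3. Me3SiOTf/2,6-lutidine gives the trimethylsilyl ether F4. The Reformatsky reagent from 6 and zinc adds to the C8 carbonyl anti to both the C3 silyloxy group and the C7 isopropenyl group to give the β-hydroxy amide F5, with the C8 configuration of 8. Et3SiOTf/2,6-lutidine gives the bis-silyl ether F6. K2CO3 in methanol removes the more labile trimethylsilyl group to give the hydroxy amide F7. Vinylmagnesium bromide then turns the amide of F7 into the vinyl ketone 10.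

2. Step 7. Hydrogen abstraction may lack site selectivity (C15 and C12 methyl groups, C7–H), or the tertiary allylic alcohols may be degraded by the peroxyl radicals, so that the C6 ketone forms inefficiently. Fallback (sets out from 13, comes back at 14): oxygen is brought to C6 by an ene reaction and an allylic shift instead of radical C–H abstraction. Photooxygenation (O2, hν, tetraphenylporphyrin, CH2Cl2, −20 °C; Schenck ene reaction steered by the C3 hydroxyl) of the trisubstituted C4=C5 bond removes a C6 hydrogen and gives the tertiary C4 hydroperoxide F8 with a C5=C6 bond. On standing in CHCl3 the Schenck rearrangement moves the peroxy group suprafacially to C6 and gives the secondary C6 hydroperoxide F9 with C4=C5 restored. Ac2O/pyridine dehydrates F9 (Kornblum–DeLaMare-type) to the enone 14.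

3. Step 15. Hydride addition to the flexible, partly hemiketal-masked C3 carbonyl may show poor facial selectivity, and conjugate reduction of the α-methylene lactone may compete. Fallback (sets out from 25, comes back at 26): reagent control on a ketone locked in the open form. Me3SiOTf/2,6-lutidine at −78 °C silylates the C10 hydroxyl to give the trimethylsilyl ether F10, which cannot close to a hemiketal. Corey–Bakshi–Shibata reduction with (S)-1-methyl-3,3-diphenyltetrahydro-1H,3H-pyrrolo[1,2-c][1,3,2]oxazaborole and catecholborane in toluene at −78 °C, in which the α-methyl-branched C4=C5 arm acts as the large group, gives the (3R)-alcohol silyl ether F11. HF·pyridine removes the silyl group to give 26.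

**Further compounds**

F1 | step 3 | vinyl carbinol silyl ether (C3–OH with vinyl trans to isopropenyl; C8–H with OSiEt3) | CC1=CC[C@@H]([C@@H](O[Si](CC)(CC)CC)[C@@]1(O)C=C)C(C)=C
F2 | step 3 | diol (C3 tertiary OH, C8 secondary OH) | CC1=CC[C@@H]([C@@H](O)[C@@]1(O)C=C)C(C)=C
F3 | step 3 | α-ketol (C8 ketone, C3–OH) | CC1=CC[C@@H](C(=O)[C@@]1(O)C=C)C(C)=C
F4 | step 3 | trimethylsilyl ether of the α-ketol (C3–OSiMe3, C8 ketone) | CC1=CC[C@@H](C(=O)[C@@]1(O[Si](C)(C)C)C=C)C(C)=C
F5 | step 3 | β-hydroxy amide (C8–OH cis to isopropenyl, C8–CH2C(=O)N(OMe)Me, C3–OSiMe3) | CC1=CC[C@@H]([C@@](O)(CC(=O)N(C)OC)[C@@]1(O[Si](C)(C)C)C=C)C(C)=C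
F6 | step 3 | bis-silyl ether (C8–OSiEt3, C3–OSiMe3, amide arm) | CC1=CC[C@@H]([C@@](O[Si](CC)(CC)CC)(CC(=O)N(C)OC)[C@@]1(O[Si](C)(C)C)C=C)C(C)=C
F7 | step 3 | hydroxy amide (C3–OH, C8–OSiEt3, amide arm) | CC1=CC[C@@H]([C@@](O[Si](CC)(CC)CC)(CC(=O)N(C)OC)[C@@]1(O)C=C)C(C)=C
F8 | step 7 | tertiary C4 hydroperoxide with C5=C6 (OOH cis to C3–OH) | C[C@@]1(OO)C=C[C@H](C(C)=C)[C@@]2(O[Si](CC)(CC)CC)C[C@@](C)(O)C=C[C@@]12O
F9 | step 7 | secondary C6 hydroperoxide with C4=C5 | CC1=C[C@H](OO)[C@H](C(C)=C)[C@@]2(O[Si](CC)(CC)CC)C[C@@](C)(O)C=C[C@@]12O
F10 | step 15 | C10 trimethylsilyl ether of 25 | C/C1=C/[C@@H]2OC(=O)C(=C)[C@@H]2[C@H](OC(=O)/C(C)=C/C)C[C@@](C)(O[Si](C)(C)C)/C=C\C1=O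
F11 | step 15 | (3R)-alcohol C10 trimethylsilyl ether | C/C1=C/[C@@H]2OC(=O)C(=C)[C@@H]2[C@H](OC(=O)/C(C)=C/C)C[C@@](C)(O[Si](C)(C)C)/C=C\[C@H]1O
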